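If the electrophile of flask theta were to be used up completely, the nucleophile would have to pay for each bond, for the acid set free by that bond, and for the protic impurity it quenches. The electrophile also balances with a dormant form, and the target balances with its isomer.

| flask | electrophile | nucleophile | protic impurity | time |
|---|---|---|---|---|
| theta | 20 mM | 1.50 equiv | 10.0 mM | 2.0 min |
| zeta | 20 mM | 3.00 equiv | 10.0 mM | 2.0 min |

1. part of the electrophile that has reacted at the end, theta
2. part of the electrophile that has reacted at the end, zeta
3. what raising the equivalents of nucleophile from its lowest to its highest value here does to the part of the electrophile that has reacted (changes below 5 percentage points count as none) (it falls / it rises / no change)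

- what has gone from electrophile into another species counts as reacted, even if it can come back
- run time (theta): 2.0 min

    electrophile + nucleophile → acid set free + target (k1 = 1.61 L mol⁻¹ s⁻¹)
    nucleophile + acid set free ⇌ protonated nucleophile, settled at all times (K2 = 43000 L mol⁻¹)
    nucleophile + protic impurity → quenched reagent (k3 = 1.40 L mol⁻¹ s⁻¹)
    target ⇌ isomer of the product (K4 = 0.127, k4 = 0.0153 s⁻¹)
    electrophile ⇌ dormant form (K5 = 0.58, k5 = 0.518 s⁻¹)

The cost of the acid can be checked in powers of ten. With binding constant K2, the ratio of bound to free acid is K2 times the free nucleophile, and its logarithm at the theta charge is 3.11. At that charge the bound form therefore outweighs the free acid, and the two stand level at a free nucleophile of 0.0233 mM. My reckoning thus charges each turnover two nucleophiles.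

For theta, C = 0.500, where the cover C is the nucleophile charge less the impurity charge, divided by two electrophile charges. Full payment needs log10 C at zero or above. Theta stands at −0.301, which makes the nucleophile its limiting reagent. Zeta has C = 1.25 and stands at 0.0969.

The half-life of the electrophile by step 1 at the theta charges, 0.24 min, is shorter than the run, so my reckoning takes the payment as complete. The dormant balance relaxes with a half-life of 0.491 s, shorter than the run, so in my reckoning the unpaid electrophile divides between free and dormant as K5 sets, and a share K5/(1+K5) counts as reacted. My reckoning thus gives 68.4% for theta and 100% for zeta.

The forecast differs, with 56% for theta, 93.6% for zeta and the verdict it rises. For theta it says “the nucleophile is therefore almost exhausted”.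

The simulation gives 72.2% for theta and 95.6% for zeta, so it rises by 23 percentage points.

In theta, formation of target and the quench ran together while free nucleophile lasted: after 0.400 min they had 65% and 67% of their turnover behind them, and at the end free nucleophile stood at 3.52% of its charge, with 6.74 mM of quenched reagent formed. The cover of 0.500 counts the protic impurity as spent, yet 33% of its charge still stood in theta at the end, and target plus isomer reached 56.1%, more than that cover, with dormant form at 16.1%. The neighbour of theta with 34 mM electrophile, equivalents held, has a cover of 0.603, which the rule turns into 74.9%; that flask gave 77.0%.

The constants were chosen freely; the rest is arithmetic.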